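**Strategy.** Everything rests on opening ring A between C1 and C2. In ring A every second carbon is heteroatom-substituted (OH on C1, Br on C3 and C5), the signature of a cyclised triketide, while C2, the carbon joined to ring B through oxygen, corresponds to an activated CH2 of the open chain. The key step exploits exactly this: a magnesium-templated Claisen cyclisation of methyl 6-(2,4-dibromophenoxy)-3,5-dioxohexanoate closes ring A in one operation and gives the symmetric 2-aryloxyphloroglucinol, with the diaryl ether already installed by a phenol alkylation. The C5 hydroxyl and one flanking hydroxyl are then exchanged for amino groups and replaced by bromine in a double Sandmeyer reaction.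

Key step: step 3

Assumption: the 2-aryloxy group is taken not to change the usual order of ammonia exchange in phloroglucinols (unhindered C5 hydroxyl first, then one flanking hydroxyl, the third not at all under these conditions).

**Route**

Step 1
Reactants: 1 2,4-dibromophenol; 2 methyl bromoacetate
Product: 3 methyl 2-(2,4-dibromophenoxy)acetate
Conditions: K2CO3, acetone, reflux
Reagents that add atoms: none
Why: Williamson ether synthesis: the phenoxide of 1 displaces bromide from the unhindered primary carbon next to the ester, and neither the aryl bromides nor the methyl ester react with K2CO3 in acetone.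

Step 2
Reactants: 3 methyl 2-(2,4-dibromophenoxy)acetate; 4 methyl acetoacetate
Product: 6 methyl 6-(2,4-dibromophenoxy)-3,5-dioxohexanoate, via dilithium dianion of methyl acetoacetate 5 (not isolated)
Conditions: 4 (2.2 equiv), LiN(iPr)2 (LDA, commercial solution, 4.2 equiv), THF, -78 to 0 °C; then 3 (1 equiv), -78 to 0 °C; 1 M HCl, 0 °C; crude 6 kept cold and used promptly
Reagents that add atoms: none
Why: γ-Acylation of a β-keto ester dianion by an ester (a crossed Claisen condensation): the terminal carbanion of 5 is its most nucleophilic site and adds to the activated α-aryloxy ester, the second equivalent of 5 absorbs the acidic proton of the diketo ester formed, and because the amide base is consumed before 3 is added the aryl bromides meet no alkyllithium or free amide.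

Step 3
Reactants: 6 methyl 6-(2,4-dibromophenoxy)-3,5-dioxohexanoate
Product: 8 2-(2,4-dibromophenoxy)benzene-1,3,5-triol, via 2-(2,4-dibromophenoxy)cyclohexane-1,3,5-trione 7 (not isolated)
Conditions: Mg(OMe)2 (commercial solution, 4 equiv), MeOH (dilute), Ar, reflux then 100 °C (sealed tube); then 2 M HCl
Reagents that add atoms: none
Why: Mg(OMe)2 turns 6 into its magnesium diketonate, and methoxide then reversibly removes a proton from C6, which is acidified by the C5 carbonyl and the aryloxy oxygen, so that the dienolate carbon C6 attacks the ester carbonyl C1 and expels methoxide to give trione 7, which enolises at once to the aromatic triol 8 (isolated after acidification). The closest known reactions are the Claisen (Dieckmann-type) cyclisation of 3,5-dioxoalkanoates and the Mg(OMe)2-mediated C-acylative cyclisation of open-chain polyketo esters and of 4-hydroxy-2-pyranones to phloroglucinols. Ring A closes in a 6-(enolendo)-exo-trig mode, and no stereocentre is formed. The step needs C-acylation through C6 instead of O-acylation through the C5 enolate oxygen and instead of retro-Claisen cleavage: magnesium chelation of the O3/O5 diketonate shields the ketones from methoxide, balances the charge of the C4,C6-dianion, activates the ester and reopens any lactone, so that O-acylation stays reversible. No other carbon–carbon closure can compete, because attack of C6 on the C3 ketone, or of C2 or C4 on any carbonyl, would give a three- or four-membered ring, and the aromatic magnesium phenoxide is the thermodynamic sink.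

Step 4
Reactants: 8 2-(2,4-dibromophenoxy)benzene-1,3,5-triol
Product: 10 3,5-diamino-2-(2,4-dibromophenoxy)phenol, via 5-amino-2-(2,4-dibromophenoxy)benzene-1,3-diol 9 (not isolated)
Conditions: 28% aq NH3 (large excess), NH4Cl (cat.), Ar, sealed vessel, 25 °C then 90 °C; crude 10 kept under Ar
Reagents that add atoms: ammonia, N
Why: Addition–elimination of ammonia on the keto tautomers of the phloroglucinol (the ammonolysis that turns phloroglucinol into 5-aminoresorcinol and then 3,5-diaminophenol) should exchange the unhindered C5 hydroxyl first and then one of the two flanking hydroxyls, which are equivalent through the C2–C5 axis, and should stop there because the diaminophenol no longer ketonises readily, while the aryl bromides and the diaryl ether are inert to copper-free aqueous ammonia.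

Step 5
Reactants: 10 3,5-diamino-2-(2,4-dibromophenoxy)phenol
Product: 12 3,5-dibromo-2-(2,4-dibromophenoxy)phenol, via arene-1,3-bis(diazonium) hydrogen sulfate 11 (not isolated)
Conditions: NaNO2, conc. H2SO4/AcOH, 0–5 °C (10 added to the preformed nitrosylsulfuric acid); then CuBr, 48% aq HBr, 0 to 70 °C
Reagents that add atoms: hydrogen bromide, Br; CuBr, [Cu]Br
Why: Tetrazotisation followed by Sandmeyer bromination: adding 10 to preformed nitrosylsulfuric acid keeps both nitrogens protonated or diazotised so that azo coupling of the meta-diamine is suppressed, both diazonium groups sit meta to the hydroxyl and so cannot collapse to a quinone diazide, and CuBr in hot concentrated HBr transfers bromine to the aryl radicals, a replacement that is routine on 2-aminodiaryl ethers.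

**Compound list**

1 | 2,4-dibromophenol | Oc1ccc(Br)cc1Br | starting material
2 | methyl bromoacetate | COC(=O)CBr | starting material
3 | methyl 2-(2,4-dibromophenoxy)acetate | COC(=O)COc1ccc(Br)cc1Br | intermediate
4 | methyl acetoacetate | COC(=O)CC(C)=O | starting material
5 | dilithium dianion of methyl acetoacetate (dilithium 1-methoxybuta-1,3-diene-1,3-diolate) | [Li+].[Li+].COC([O-])=CC([O-])=C | intermediate (not isolated)
6 | methyl 6-(2,4-dibromophenoxy)-3,5-dioxohexanoate | COC(=O)CC(=O)CC(=O)COc1ccc(Br)cc1Br | intermediate
7 | 2-(2,4-dibromophenoxy)cyclohexane-1,3,5-trione | O=C1CC(=O)C(Oc2ccc(Br)cc2Br)C(=O)C1 | intermediate (not isolated)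
8 | 2-(2,4-dibromophenoxy)benzene-1,3,5-triol | Oc1cc(O)c(Oc2ccc(Br)cc2Br)c(O)c1 | intermediate
9 | 5-amino-2-(2,4-dibromophenoxy)benzene-1,3-diol | Nc1cc(O)c(Oc2ccc(Br)cc2Br)c(O)c1 | intermediate (not isolated)
10 | 3,5-diamino-2-(2,4-dibromophenoxy)phenol | Nc1cc(N)c(Oc2ccc(Br)cc2Br)c(O)c1 | intermediate
11 | 4-(2,4-dibromophenoxy)-5-hydroxybenzene-1,3-bis(diazonium) bis(hydrogen sulfate) | N#[N+]c1cc([N+]#N)c(Oc2ccc(Br)cc2Br)c(O)c1.OS(=O)(=O)[O-].OS(=O)(=O)[O-] | intermediate (not isolated)
12 | 3,5-dibromo-2-(2,4-dibromophenoxy)phenol | Oc1cc(Br)cc(Br)c1Oc1ccc(Br)cc1Br | target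

**Count and risks**

Total step count: 5. Longest linear sequence: 5 steps (1 → 3 → 6 → 8 → 10 → 12).

Steps most likely to fail:

1. Step 3 (key step). The terminal carbanion may never build up to a useful level, so that the chain lactonises through oxygen, is cut by retro-Claisen attack of methoxide, or condenses intermolecularly faster than ring A closes. Fallback (sets out from 1, rejoins at 8): the ring would be assembled from two doubly activated partners instead of one weakly acidic chain. 2,4-Dibromophenol 1 would be alkylated with dimethyl chloromalonate (K2CO3, acetone) to give dimethyl 2-(2,4-dibromophenoxy)malonate F1. A Claisen–Dieckmann condensation of this with dimethyl 3-oxopentanedioate (NaOMe, MeOH, reflux), the classical malonate route to phloroglucinol carboxylates, should give dimethyl 5-(2,4-dibromophenoxy)-2,4,6-trihydroxybenzene-1,3-dicarboxylate F2. Saponification (aq NaOH, Ar, reflux), acidification and gentle warming should remove both carboxyl groups and deliver 8.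

2. Step 5. Tetrazotisation may be incomplete and lead to azo coupling of the electron-rich ring. The aryl radical next to the aryloxy group may close onto ring B (Pschorr-type), or the diazonium groups may be hydrolysed or reduced instead of brominated. Fallback (sets out from 8, rejoins at 12, so the diamine is bypassed as well): the oxygen-to-bromine exchange would go through aryl triflates.
   - Tf2O (2.0 equiv), 2,6-lutidine, CH2Cl2, -78 °C should sulfonylate the unhindered C5 hydroxyl first and then one flanking hydroxyl, giving 4-(2,4-dibromophenoxy)-5-hydroxy-1,3-phenylene bis(trifluoromethanesulfonate) F3 after chromatography. Once C5 has reacted, any second triflation gives this pattern.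
   - MOMCl, iPr2NEt, CH2Cl2 would cap the remaining phenol as 4-(2,4-dibromophenoxy)-5-(methoxymethoxy)-1,3-phenylene bis(trifluoromethanesulfonate) F4.
   - The known ruthenium-catalysed triflate-to-bromide exchange ([(C5Me5)Ru(MeCN)3]OTf, LiBr, 1,3-dimethylimidazolidin-2-one, 100 °C), to which aryl bromides are inert, should give 1,5-dibromo-2-(2,4-dibromophenoxy)-3-(methoxymethoxy)benzene F5.
   - HCl in MeOH would release 12.

3. Step 4. The second exchange may stall at the mono-amine stage or occur at both flanking positions, and the aminophenols may oxidise during the long contact with base. Fallback (sets out from 8, rejoins at 10): a removable primary amine would be used with azeotropic removal of water instead of aqueous ammonia. Condensation of 8 with 2,4-dimethoxybenzylamine (toluene, cat. AcOH, Dean–Stark, Ar) should give the less oxidation-prone 2-(2,4-dibromophenoxy)-3,5-bis[(2,4-dimethoxybenzyl)amino]phenol F6, the bulky amine favouring C5 and then a single flanking position. Acidolysis (TFA, Et3SiH, CH2Cl2, 40 °C) would cleave both benzyl groups and give 10.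

**Further compounds**

F1 | step 3 | dimethyl 2-(2,4-dibromophenoxy)malonate | COC(=O)C(Oc1ccc(Br)cc1Br)C(=O)OC
F2 | step 3 | dimethyl 5-(2,4-dibromophenoxy)-2,4,6-trihydroxybenzene-1,3-dicarboxylate | COC(=O)c1c(O)c(C(=O)OC)c(O)c(Oc2ccc(Br)cc2Br)c1O
F3 | step 5 | 4-(2,4-dibromophenoxy)-5-hydroxy-1,3-phenylene bis(trifluoromethanesulfonate) | Oc1cc(OS(=O)(=O)C(F)(F)F)cc(OS(=O)(=O)C(F)(F)F)c1Oc1ccc(Br)cc1Br
F4 | step 5 | 4-(2,4-dibromophenoxy)-5-(methoxymethoxy)-1,3-phenylene bis(trifluoromethanesulfonate) | COCOc1cc(OS(=O)(=O)C(F)(F)F)cc(OS(=O)(=O)C(F)(F)F)c1Oc1ccc(Br)cc1Br
F5 | step 5 | 1,5-dibromo-2-(2,4-dibromophenoxy)-3-(methoxymethoxy)benzene | COCOc1cc(Br)cc(Br)c1Oc1ccc(Br)cc1Br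
F6 | step 4 | 2-(2,4-dibromophenoxy)-3,5-bis[(2,4-dimethoxybenzyl)amino]phenol | COc1ccc(CNc2cc(NCc3ccc(OC)cc3OC)c(Oc3ccc(Br)cc3Br)c(O)c2)c(OC)c1
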